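(Readings and results come from a simulation from invented constants, and the scatter is random.)

**Two plateaus.** Ring ends as a larger fraction of the charge in Thursday's flask than in Monday's: the last two readings average 15.0% at 0.14 M charged, against 6.70% at 0.70 M.

| flask | starting material | remark | time |
|---|---|---|---|
| Thursday's | 0.14 M | run made earlier |  |
| Monday's | 0.70 M | run made earlier |  |
| theta | 0.20 M |  | 80 min |
| delta | 0.40 M |  | 80 min |
| gamma | 0.80 M |  | 80 min |

| run | time / min | ring / % | starting material / % |
|---|---|---|---|
| Thursday's | 20.0 | 24.9 | 1.0 |
| Thursday's | 40.0 | 16.7 | 0.3 |
| Thursday's | 60.0 | 16.0 | 0 |
| Thursday's | 80.0 | 14.1 | 0.5 |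
| Monday's | 6.00 | 15.5 | 3.8 |
| Monday's | 15.0 | 9.8 | 0 |
| Monday's | 30.0 | 7.0 | 0 |
| Monday's | 80.0 | 6.4 | 0 |

(scatter of a reading: 1 percentage point)

- what was read earlier has a scatter of 1 percentage point, one standard deviation
- a reading or a percentage of ring counts all its forms, free or not
- the concentration of ring that is asked is that of its free form alone
- "hardly changes" means that all values lie within two and a half points (for a concentration: within two and a half percent of the largest)
- a reading of starting material is of its free form alone

1. [ring] (only what is free in solution) at the end for theta, delta, gamma, in this order
2. how the row runs (hardly changes / rises, then falls / rises all the way / falls all the way / falls, then rises)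

**Counting lives.** Should we leave the time at 80 min? We define the fade life (a relaxation half-life) as the time over which ring's excess above its plateau drops by a factor of 2. Thursday's starting material already reads 1.0% at 20.0 min, so we take the excess from that reading to the next and get 7.76 min. Monday's readings give 5.98 min. Both are readings, and each point carries a scatter of 1 percentage point. We count with the longer: the planned time holds 10.3 fade lives. Since it is much longer than one life, we leave the time unchanged and expect each flask to stand on its plateau at the end.

**Our row.** Between the two runs the plateau fraction falls as the charge to the power 0.503. This gives 12.6% for theta, 8.88% for delta and 6.26% for gamma, which is a little beyond Monday's charge. We take the end ring as free, so these fractions mean 0.0252 M, 0.0355 M and 0.0501 M, a rising row.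

**The forecast.** It differs from our row: it holds that “free ring is fixed at a critical concentration set by K, whatever the charge”, and gives 0.016 M, 0.016 M and 0.016 M, a row that hardly changes.

**The result.** The flasks end at 0.0247 M, 0.0329 M and 0.0399 M, a row that rises all the way, with gamma below our figure.

    starting material → ring (k = 0.235 min⁻¹)
    2 starting material → open dimer (k = 1.53 L mol⁻¹ min⁻¹)
    ring ⇌ isomer of the product (K = 2.70, k = 0.0573 min⁻¹)
    starting material + ring ⇌ idle adduct, settled at all times (K = 2.60 L mol⁻¹)
    starting material + open dimer → open trimer (k = 1.72 L mol⁻¹ min⁻¹)
    2 starting material → self-condensation product (k = 7.26 × 10⁻⁵ L mol⁻¹ min⁻¹)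

**What ran.** In theta, starting material went early into ring and open dimer, half of the turnover to ring being done by 1.69 min, and ring then passed on to the isomer of the product, with 62% of that turnover done by 16.0 min. Between 40.0 min and 80.0 min we count 5.16 fade lives with our reading of 7.76 min, an estimate that carries the scatter of the readings; over that span theta's ring went from 14.2% to 12.4%, standing at 12.3% at 800 min, and gamma's went from 5.66% to 4.98%, standing at 4.95%.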